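**Retrosynthetic overview**
1. Kukoamine A ⇒ two amide C–N disconnections at N1 and N12, giving free spermine and two dihydrocaffeoyl donors, with no protecting groups on N4/N9 or on the catechols.
2. The acyl donor is methyl dihydrocaffeate, made by esterifying dihydrocaffeic acid.
3. Site selection (terminal NH2 over internal NH, N over phenolic O) is left to the catalyst in the amide-forming step.
4. No ring is formed; both arene rings arrive intact with the acid.

Assumption: the target has no stereocentre (it is achiral), so "single enantiomer" is read as the single constitution shown and no stereocontrol is needed.

**Step 1**
Reactants: 1 3-(3,4-dihydroxyphenyl)propanoic acid (dihydrocaffeic acid)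
Product: 2 methyl 3-(3,4-dihydroxyphenyl)propanoate
Conditions: MeOH (solvent), conc. H2SO4 (5 mol %), reflux, 6 h, N2; concentrate, EtOAc/aq. NaHCO3 wash
Reagents that add atoms: methanol, CO
Why: Fischer esterification; acid-catalysed acyl substitution in excess methanol drives the equilibrium to the ester, the phenols are neither esterified nor etherified under these conditions, and no stereocentre is involved.

**Step 2**
Reactants: 2 methyl 3-(3,4-dihydroxyphenyl)propanoate (2.2 equiv); 3 spermine (free base, 1.0 equiv)
Product: 5 kukoamine A, via N1-dihydrocaffeoylspermine 4 (not isolated)
Conditions: Novozym 435 (immobilised Candida antarctica lipase B, about 100 mg per mmol of 3), 5 Å MS, degassed 2-methyl-2-butanol, 55 °C, Ar, 48–72 h; filter, concentrate, triturate with EtOAc to remove excess 2, C18 chromatography (H2O/MeOH) under Ar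
Reagents that add atoms: none
Why: Proposed new method: lipase-catalysed, protecting-group-free N1,N12-bis-aminolysis of a catechol ester by free spermine, which to my knowledge has not been shown for an unprotected tetraamine or for a free-catechol acyl donor in a basic polyamine medium; Ser105 of the lipase is acylated by the unhindered ester 2 (methanol is released and trapped by the sieves), and this acyl-enzyme is attacked only by a terminal CH2NH2 group, because the narrow nucleophile pocket (the one that limits the medium substituent of secondary alcohols to about ethyl) cannot place an internal dialkylamine nitrogen carrying propyl and butyl arms on the attack trajectory under His224 general-base assistance; phenols are not acyl acceptors for this enzyme and uncatalysed aminolysis of a methyl ester is negligible at 55 °C, so mono-amide 4 forms first and its remaining NH2 terminus reacts again to give 5; the closest known reaction type is lipase-catalysed aminolysis of alkyl esters by simple primary amines and diamines, together with lipase transesterification of dihydrocaffeate esters with alcohols; no stereocentre is formed.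

**Compound list**
1 | 3-(3,4-dihydroxyphenyl)propanoic acid (dihydrocaffeic acid) | O=C(O)CCc1ccc(O)c(O)c1 | starting material
2 | methyl 3-(3,4-dihydroxyphenyl)propanoate | COC(=O)CCc1ccc(O)c(O)c1 | intermediate
3 | spermine (N1,N1'-(butane-1,4-diyl)bis(propane-1,3-diamine)) | NCCCNCCCCNCCCN | starting material
4 | N1-dihydrocaffeoylspermine, N-[3-({4-[(3-aminopropyl)amino]butyl}amino)propyl]-3-(3,4-dihydroxyphenyl)propanamide | O=C(CCc1ccc(O)c(O)c1)NCCCNCCCCNCCCN | intermediate
5 | kukoamine A (N1,N12-bis(dihydrocaffeoyl)spermine) | O=C(CCc1ccc(O)c(O)c1)NCCCNCCCCNCCCNC(=O)CCc1ccc(O)c(O)c1 | target

**Step count and risks**
Total step count: 2. Longest linear sequence: 2 steps (1 → 2 → 5).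

The route has only two steps, so both are listed, the riskier first.

Risk 1, step 2 (the proposed new step). Possible failures: the reaction stalls at mono-amide 4; ammonium catecholate salts of 2 and 3 precipitate or inhibit the enzyme; traces of O2 oxidise the catechol to an o-quinone in the basic medium. Fallback with known chemistry, which replaces catalyst control by a stoichiometric active ester whose steric preference selects the primary amines: it sets out from compound 1, which is treated with N-hydroxysuccinimide (1.1 equiv) and DCC (1.05 equiv) in THF at 0 °C to room temperature to give succinimidyl dihydrocaffeate F1 after filtration of the urea. F1 (2.05 equiv) is then added slowly to spermine 3 in DMF/CH2Cl2 at −20 °C and warmed to room temperature, and the terminal bis-amide is separated from minor N4-acylated isomers by reversed-phase HPLC. The fallback comes back to the route at compound 5.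

Risk 2, step 1. Possible failures: incomplete conversion or darkening of the catechol on prolonged acidic reflux. Fallback that changes the bond being made (the O–CH3 bond by SN2 instead of the acyl C–O bond): it sets out from compound 1, whose carboxylate is formed with KHCO3 (1.1 equiv) in DMF and alkylated with MeI (1.2 equiv) at room temperature; bicarbonate is too weak a base to deprotonate the catechol, so only the carboxylate is methylated. The fallback comes back to the route at compound 2 and makes no compound outside the list (F0).

**Further compounds**
F1 | step 2 | 2,5-dioxopyrrolidin-1-yl 3-(3,4-dihydroxyphenyl)propanoate (succinimidyl dihydrocaffeate) | O=C(CCc1ccc(O)c(O)c1)ON1C(=O)CCC1=O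
F0 | step 1 | none | none
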